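**Plan**

- Retrosynthetic cuts, in order (locants of the hexahydro-1H-indene core: C1 CHMe, C2 C=O, C3 CHEt, C3a/C7a ring fusion, C4/C5 quaternary, C6=C7): CO2H from CO2Me; ring B (cyclopentanone) at C1–C2 and C3–C3a; the C1–O bond of the resulting carbinol ether; C7a–C1 (acetyl onto a dienyl triflate); the C5 dienyl arm (from butynyl, from carboxyl); ring A by Diels–Alder.
- Enabling feature: C1–C7a–C3a of ring B is an allyl unit once C7a=C3a is a ring alkene next to C6=C7. The C2–C3 unit then sits as a but-1-enyl ether on a C1 oxygen, and this allyl vinyl ether is an isomer of the cyclopentanone.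
- Forward order: ring A first (2-silyloxydiene + 3,4-diethylfuran-2,5-dione, both quaternary carbons at once), alkaloid-catalysed methanolysis, C5 arm, then enone, dienyl triflate, methyl ketone, (R)-carbinol, butenyl ether. Ring B comes last, by Claisen shift (C3–C3a) and rhodium hydroacylation (C2–C1) in one flask.
- Stereochemistry: cis C4/C5 from the cyclic dienophile, absolute sense from a catalyst-controlled regiodivergent ring opening (half of the racemate is discarded there). The carbinol comes from CBS reduction and is relayed to C3a and C3 by the suprafacial chair [3,3] shift. C7a–H comes from Rh–H delivery through the C3 tether (trans fusion); C1 and C3 are equilibrated last.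

Key step: step 13

Remark: 3,4-diethylfuran-2,5-dione (3) and (E)-1-iodobut-1-ene (21) are taken as purchasable; "dienyl" below always means (1E,3E)-2-ethyl-4-phenylbuta-1,3-dien-1-yl.

**Step 1**
Reactants: 1 3-methylbut-3-en-2-one
Product: 2 tert-butyl(dimethyl)[(3-methylbuta-1,3-dien-2-yl)oxy]silane
Conditions: TBSOTf, Et3N, CH2Cl2, 0 °C
Reagents that add atoms: tert-butyldimethylsilyl trifluoromethanesulfonate, CC(C)(C)[Si](C)(C)OS(=O)(=O)C(F)(F)F
Why: Soft enolisation and O-silylation of the enone (silyl dienol ether formation) should give the 2-silyloxydiene; no stereocentre is formed.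

**Step 2**
Reactants: 2 tert-butyl(dimethyl)[(3-methylbuta-1,3-dien-2-yl)oxy]silane; 3 3,4-diethylfuran-2,5-dione
Product: 4 rac-(3aR,7aS)-5-[tert-butyl(dimethyl)silyl]oxy-3a,7a-diethyl-6-methyl-3a,4,7,7a-tetrahydro-2-benzofuran-1,3-dione
Conditions: toluene, BHT (cat.), sealed tube, 160 °C
Reagents that add atoms: none
Why: Thermal Diels–Alder cycloaddition of the electron-rich diene with the doubly activated tetrasubstituted anhydride should form both quaternary carbons at once; the cyclic dienophile forces the two ethyl groups cis, its symmetry removes any regiochemical question, and the product is racemic with a regiodefined silyl enol ether.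

**Step 3**
Reactants: 4 rac-(3aR,7aS)-5-[tert-butyl(dimethyl)silyl]oxy-3a,7a-diethyl-6-methyl-3a,4,7,7a-tetrahydro-2-benzofuran-1,3-dione
Product: 5 (1S,6R)-4-[tert-butyl(dimethyl)silyl]oxy-1,6-diethyl-6-(methoxycarbonyl)-3-methylcyclohex-3-ene-1-carboxylic acid
Conditions: hydroquinidine or hydroquinine anthraquinone-1,4-diyl diether, (DHQD)2AQN or (DHQ)2AQN (20 mol%, the pseudoenantiomer appropriate for 5), MeOH (10 equiv), Et2O, −20 °C; silica gel separation
Reagents that add atoms: methanol, CO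
Why: Cinchona-alkaloid-catalysed anhydride alcoholysis run as a regiodivergent (parallel kinetic) resolution: the catalyst should open the carbonyl of one prochirality sense in each enantiomer of the pseudo-meso anhydride, so the (3aR,7aS) half gives 5 and the mirror-image half a constitutional isomer that is separated, which fixes the absolute configuration of both quaternary carbons and tells the two carboxyl groups apart.

**Step 4**
Reactants: 5 (1S,6R)-4-[tert-butyl(dimethyl)silyl]oxy-1,6-diethyl-6-(methoxycarbonyl)-3-methylcyclohex-3-ene-1-carboxylic acid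
Product: 7 methyl (1R,6S)-3-[tert-butyl(dimethyl)silyl]oxy-1,6-diethyl-6-formyl-4-methylcyclohex-3-ene-1-carboxylate, via acid chloride 6 (not isolated)
Conditions: 1-chloro-N,N,2-trimethylprop-1-en-1-amine, CH2Cl2, 0 °C; LiAlH(Ot-Bu)3, THF, −78 °C
Reagents that add atoms: none
Why: Neutral acid chloride formation with the α-chloroenamine followed by hindered-hydride reduction of the acid chloride should stop at the aldehyde, while the neopentyl methyl ester and the silyl enol ether stay untouched.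

**Step 5**
Reactants: 7 methyl (1R,6S)-3-[tert-butyl(dimethyl)silyl]oxy-1,6-diethyl-6-formyl-4-methylcyclohex-3-ene-1-carboxylate
Product: 8 methyl (1R,6R)-3-[tert-butyl(dimethyl)silyl]oxy-1,6-diethyl-6-ethynyl-4-methylcyclohex-3-ene-1-carboxylate
Conditions: dimethyl (1-diazo-2-oxopropyl)phosphonate, K2CO3, MeOH, rt
Reagents that add atoms: dimethyl (1-diazo-2-oxopropyl)phosphonate, CC(=O)C(=[N+]=[N-])P(=O)(OC)OC
Why: Ohira–Bestmann (Seyferth–Gilbert) homologation should convert the hindered, non-enolisable aldehyde into the terminal alkyne under mild base.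

**Step 6**
Reactants: 8 methyl (1R,6R)-3-[tert-butyl(dimethyl)silyl]oxy-1,6-diethyl-6-ethynyl-4-methylcyclohex-3-ene-1-carboxylate
Product: 10 methyl (1R,6R)-6-(but-1-yn-1-yl)-3-[tert-butyl(dimethyl)silyl]oxy-1,6-diethyl-4-methylcyclohex-3-ene-1-carboxylate, via lithium acetylide 9 (not isolated)
Conditions: LiN(i-Pr)2, THF, −78 °C; EtI, DMPU, −78 °C to rt
Reagents that add atoms: iodoethane, CCI
Why: Acetylide alkylation (SN2) with iodoethane; the ester has no α-hydrogen and is shielded by two quaternary carbons.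

**Step 7**
Reactants: 10 methyl (1R,6R)-6-(but-1-yn-1-yl)-3-[tert-butyl(dimethyl)silyl]oxy-1,6-diethyl-4-methylcyclohex-3-ene-1-carboxylate; 11 (E)-(2-bromoethenyl)benzene
Product: 14 methyl (1R,6R)-3-[tert-butyl(dimethyl)silyl]oxy-1,6-diethyl-6-[(1E,3E)-2-ethyl-4-phenylbuta-1,3-dien-1-yl]-4-methylcyclohex-3-ene-1-carboxylate, via alkenylzirconocene chloride 12 (not isolated), via alkenylzinc chloride 13 (not isolated)
Conditions: Cp2Zr(H)Cl, THF, 50 °C; ZnCl2; Pd(PPh3)4 (5 mol%), THF, rt to 50 °C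
Reagents that add atoms: none
Why: Hydrozirconation is a syn addition that puts zirconium on the alkyne carbon remote from the quaternary centre, and zirconium-to-zinc transmetalation with Negishi coupling (zerovalent palladium) proceeds with retention at both partners, so the trisubstituted (1E,3E)-diene geometry follows from the mechanism.

**Step 8**
Reactants: 14 methyl (1R,6R)-3-[tert-butyl(dimethyl)silyl]oxy-1,6-diethyl-6-[(1E,3E)-2-ethyl-4-phenylbuta-1,3-dien-1-yl]-4-methylcyclohex-3-ene-1-carboxylate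
Product: 15 methyl (1R,2S)-1,2-diethyl-2-[(1E,3E)-2-ethyl-4-phenylbuta-1,3-dien-1-yl]-4-methyl-5-oxocyclohex-3-ene-1-carboxylate
Conditions: Pd(OAc)2 (1.1 equiv), MeCN, 40 °C
Reagents that add atoms: none
Why: Saegusa–Ito oxidation: the silyl enol ether laid down by the Diels–Alder step gives a regiodefined palladium enolate (divalent palladium), and β-hydride elimination toward the ring CH2 should give the endocyclic 2-methyl enone.

**Step 9**
Reactants: 15 methyl (1R,2S)-1,2-diethyl-2-[(1E,3E)-2-ethyl-4-phenylbuta-1,3-dien-1-yl]-4-methyl-5-oxocyclohex-3-ene-1-carboxylate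
Product: 17 methyl (1R,6S)-1,6-diethyl-6-[(1E,3E)-2-ethyl-4-phenylbuta-1,3-dien-1-yl]-4-methyl-3-[(trifluoromethanesulfonyl)oxy]cyclohexa-2,4-diene-1-carboxylate, via potassium dienolate 16 (not isolated)
Conditions: KN(SiMe3)2, THF, −78 °C; PhNTf2; aq NH4Cl
Reagents that add atoms: N-phenylbis(trifluoromethanesulfonimide), O=S(=O)(N(c1ccccc1)S(=O)(=O)C(F)(F)F)C(F)(F)F
Why: Kinetic α'-deprotonation (the only enolisable position, since the γ-carbon is quaternary) gives the cross-conjugated dienolate, and O-triflation should give the 2-triflyloxy-1,3-diene.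

**Step 10**
Reactants: 17 methyl (1R,6S)-1,6-diethyl-6-[(1E,3E)-2-ethyl-4-phenylbuta-1,3-dien-1-yl]-4-methyl-3-[(trifluoromethanesulfonyl)oxy]cyclohexa-2,4-diene-1-carboxylate
Product: 19 methyl (1R,6S)-3-acetyl-1,6-diethyl-6-[(1E,3E)-2-ethyl-4-phenylbuta-1,3-dien-1-yl]-4-methylcyclohexa-2,4-diene-1-carboxylate, via ethoxyvinyl diene 18 (not isolated)
Conditions: tributyl(1-ethoxyvinyl)stannane, Pd(PPh3)4 (5 mol%), LiCl, THF, 65 °C; 1 M HCl, rt
Reagents that add atoms: tributyl(1-ethoxyvinyl)stannane, CCCC[Sn](CCCC)(CCCC)C(=C)OCC; water, O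
Why: Stille coupling of the alkenyl triflate with an acetyl anion equivalent, then acid hydrolysis of the enol ether, should give the dienyl methyl ketone.

**Step 11**
Reactants: 19 methyl (1R,6S)-3-acetyl-1,6-diethyl-6-[(1E,3E)-2-ethyl-4-phenylbuta-1,3-dien-1-yl]-4-methylcyclohexa-2,4-diene-1-carboxylate
Product: 20 methyl (1R,6S)-1,6-diethyl-6-[(1E,3E)-2-ethyl-4-phenylbuta-1,3-dien-1-yl]-3-[(1R)-1-hydroxyethyl]-4-methylcyclohexa-2,4-diene-1-carboxylate
Conditions: (S)-1-methyl-3,3-diphenyltetrahydro-1H,3H-pyrrolo[1,2-c][1,3,2]oxazaborole (20 mol%), catecholborane, toluene, −78 °C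
Reagents that add atoms: none
Why: Corey–Bakshi–Shibata reduction under reagent control: with the α-branched dienyl group as the large and methyl as the small substituent, the (S)-oxazaborolidine should give the (R)-carbinol.

**Step 12**
Reactants: 20 methyl (1R,6S)-1,6-diethyl-6-[(1E,3E)-2-ethyl-4-phenylbuta-1,3-dien-1-yl]-3-[(1R)-1-hydroxyethyl]-4-methylcyclohexa-2,4-diene-1-carboxylate; 21 (E)-1-iodobut-1-ene
Product: 22 methyl (1R,6S)-3-{(1R)-1-[(1E)-but-1-en-1-yloxy]ethyl}-1,6-diethyl-6-[(1E,3E)-2-ethyl-4-phenylbuta-1,3-dien-1-yl]-4-methylcyclohexa-2,4-diene-1-carboxylate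
Conditions: CuI (10 mol%), 3,4,7,8-tetramethyl-1,10-phenanthroline (20 mol%), Cs2CO3, toluene, 80 °C
Reagents that add atoms: none
Why: Copper-catalysed Ullmann-type C–O coupling of an alcohol with an alkenyl iodide retains the alkene geometry and leaves the carbinol centre untouched, giving the allyl (E)-but-1-enyl ether.

**Step 13**
Reactants: 22 methyl (1R,6S)-3-{(1R)-1-[(1E)-but-1-en-1-yloxy]ethyl}-1,6-diethyl-6-[(1E,3E)-2-ethyl-4-phenylbuta-1,3-dien-1-yl]-4-methylcyclohexa-2,4-diene-1-carboxylate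
Product: 24 methyl (1R,3S,3aR,4R,5R,7aR)-3,4,5-triethyl-5-[(1E,3E)-2-ethyl-4-phenylbuta-1,3-dien-1-yl]-1,7-dimethyl-2-oxo-2,3,3a,4,5,7a-hexahydro-1H-indene-4-carboxylate, via enal 23 (not isolated)
Conditions: [Rh(Ph2PCH2CH2PPh2)]BF4 (10 mol%), 1,2-dichloroethane, sealed tube, 110 °C
Reagents that add atoms: none
Why: Proposed new method: heating triggers a chair-like Claisen [3,3] shift that forms C3–C3a on the ring face syn to the departing C–O bond and leaves enal 23 with an exocyclic ethylidene at C7a; the cationic monovalent rhodium then adds the formyl C–H bond, the acyl rhodium hydride inserts the ethylidene (H to C7a, Rh to C1) and reductive elimination forms C2–C1. The closest known reaction is the rhodium-catalysed tandem Claisen rearrangement–hydroacylation of simple allyl vinyl ethers to cyclopentanones; new here is hydroacylation of a trisubstituted exocyclic alkene that is part of a semicyclic diene. Ring B closes by reductive elimination from a six-membered acyl rhodacycle, formally a 5-endo closure onto the alkene that only this metallacycle route allows. C3a is set by chirality transfer from the (R)-carbinol through the rotamer that turns the carbinol methyl away from the C7 methyl, C3 by the (E)-enol ether in the chair, C7a by hydride delivery from rhodium tethered through C3 (H cis to the C3a–C3 bond, hence trans fusion), and C1 by syn addition (expected as the epimer, corrected in step 14). The step needs 1,2- over 1,4-hydroacylation of the diene and insertion over decarbonylation: the short tether lets Rh–H reach only C7a/C1, the two ring sp3 carbons are quaternary so no hydrogen shift can scramble the diene, and the chelating diphosphine cation disfavours CO loss.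

**Step 14**
Reactants: 24 methyl (1R,3S,3aR,4R,5R,7aR)-3,4,5-triethyl-5-[(1E,3E)-2-ethyl-4-phenylbuta-1,3-dien-1-yl]-1,7-dimethyl-2-oxo-2,3,3a,4,5,7a-hexahydro-1H-indene-4-carboxylate
Product: 25 (1S,3S,3aR,4R,5R,7aR)-3,4,5-triethyl-5-[(1E,3E)-2-ethyl-4-phenylbuta-1,3-dien-1-yl]-1,7-dimethyl-2-oxo-2,3,3a,4,5,7a-hexahydro-1H-indene-4-carboxylic acid
Conditions: NaSEt, DMF, 90 °C; 1 M HCl
Reagents that add atoms: none
Why: SN2 demethylation by thiolate at the O–CH3 carbon frees the hindered acid without attack at the shielded carbonyl, and the basic medium should equilibrate the two α-keto centres C1 and C3 to the all-trans cyclopentanone (each α-substituent trans to the neighbouring ring-fusion bond), which inverts C1.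

**Compound list**

1 | 3-methylbut-3-en-2-one | CC(=O)C(C)=C | starting material
2 | tert-butyl(dimethyl)[(3-methylbuta-1,3-dien-2-yl)oxy]silane | C=C(C)C(=C)O[Si](C)(C)C(C)(C)C | intermediate
3 | 3,4-diethylfuran-2,5-dione | CCC1=C(CC)C(=O)OC1=O | starting material
4 | rac-(3aR,7aS)-5-[tert-butyl(dimethyl)silyl]oxy-3a,7a-diethyl-6-methyl-3a,4,7,7a-tetrahydro-2-benzofuran-1,3-dione (racemate; the enantiomer drawn leads on) | O=C3[C@@]1(CC)CC(C)=C(O[Si](C)(C)C(C)(C)C)C[C@@]1(CC)C(=O)O3 | intermediate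
5 | (1S,6R)-4-[tert-butyl(dimethyl)silyl]oxy-1,6-diethyl-6-(methoxycarbonyl)-3-methylcyclohex-3-ene-1-carboxylic acid | OC(=O)[C@@]1(CC)CC(C)=C(O[Si](C)(C)C(C)(C)C)C[C@@]1(CC)C(=O)OC | intermediate
6 | methyl (1R,6S)-3-[tert-butyl(dimethyl)silyl]oxy-6-(chlorocarbonyl)-1,6-diethyl-4-methylcyclohex-3-ene-1-carboxylate (acid chloride) | ClC(=O)[C@@]1(CC)CC(C)=C(O[Si](C)(C)C(C)(C)C)C[C@@]1(CC)C(=O)OC | intermediate
7 | methyl (1R,6S)-3-[tert-butyl(dimethyl)silyl]oxy-1,6-diethyl-6-formyl-4-methylcyclohex-3-ene-1-carboxylate | O=C[C@@]1(CC)CC(C)=C(O[Si](C)(C)C(C)(C)C)C[C@@]1(CC)C(=O)OC | intermediate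
8 | methyl (1R,6R)-3-[tert-butyl(dimethyl)silyl]oxy-1,6-diethyl-6-ethynyl-4-methylcyclohex-3-ene-1-carboxylate | C#C[C@@]1(CC)CC(C)=C(O[Si](C)(C)C(C)(C)C)C[C@@]1(CC)C(=O)OC | intermediate
9 | lithium acetylide of 8 | [Li]C#C[C@@]1(CC)CC(C)=C(O[Si](C)(C)C(C)(C)C)C[C@@]1(CC)C(=O)OC | intermediate
10 | methyl (1R,6R)-6-(but-1-yn-1-yl)-3-[tert-butyl(dimethyl)silyl]oxy-1,6-diethyl-4-methylcyclohex-3-ene-1-carboxylate | CCC#C[C@@]1(CC)CC(C)=C(O[Si](C)(C)C(C)(C)C)C[C@@]1(CC)C(=O)OC | intermediate
11 | (E)-(2-bromoethenyl)benzene | Br/C=C/c1ccccc1 | starting material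
12 | alkenylzirconocene chloride from 10 (Cp2ZrCl on the ethyl-bearing alkene carbon, ethyl cis to the ring) | CC/C([Zr](Cl)(C2C=CC=C2)C2C=CC=C2)=C\[C@@]1(CC)CC(C)=C(O[Si](C)(C)C(C)(C)C)C[C@@]1(CC)C(=O)OC | intermediate
13 | alkenylzinc chloride from 12 (same geometry) | CC/C([Zn]Cl)=C\[C@@]1(CC)CC(C)=C(O[Si](C)(C)C(C)(C)C)C[C@@]1(CC)C(=O)OC | intermediate
14 | methyl (1R,6R)-3-[tert-butyl(dimethyl)silyl]oxy-1,6-diethyl-6-[(1E,3E)-2-ethyl-4-phenylbuta-1,3-dien-1-yl]-4-methylcyclohex-3-ene-1-carboxylate | CCC(/C=C/c1ccccc1)=C\[C@@]1(CC)CC(C)=C(O[Si](C)(C)C(C)(C)C)C[C@@]1(CC)C(=O)OC | intermediate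
15 | methyl (1R,2S)-1,2-diethyl-2-[(1E,3E)-2-ethyl-4-phenylbuta-1,3-dien-1-yl]-4-methyl-5-oxocyclohex-3-ene-1-carboxylate | CCC(/C=C/c1ccccc1)=C\[C@@]1(CC)C=C(C)C(=O)C[C@@]1(CC)C(=O)OC | intermediate
16 | potassium dienolate of 15 | CCC(/C=C/c1ccccc1)=C\[C@@]1(CC)C=C(C)C([O-])=C[C@@]1(CC)C(=O)OC.[K+] | intermediate
17 | methyl (1R,6S)-1,6-diethyl-6-[(1E,3E)-2-ethyl-4-phenylbuta-1,3-dien-1-yl]-4-methyl-3-[(trifluoromethanesulfonyl)oxy]cyclohexa-2,4-diene-1-carboxylate | CCC(/C=C/c1ccccc1)=C\[C@@]1(CC)C=C(C)C(OS(=O)(=O)C(F)(F)F)=C[C@@]1(CC)C(=O)OC | intermediate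
18 | methyl (1R,6S)-3-(1-ethoxyethenyl)-1,6-diethyl-6-[(1E,3E)-2-ethyl-4-phenylbuta-1,3-dien-1-yl]-4-methylcyclohexa-2,4-diene-1-carboxylate | CCC(/C=C/c1ccccc1)=C\[C@@]1(CC)C=C(C)C(C(=C)OCC)=C[C@@]1(CC)C(=O)OC | intermediate
19 | methyl (1R,6S)-3-acetyl-1,6-diethyl-6-[(1E,3E)-2-ethyl-4-phenylbuta-1,3-dien-1-yl]-4-methylcyclohexa-2,4-diene-1-carboxylate | CCC(/C=C/c1ccccc1)=C\[C@@]1(CC)C=C(C)C(C(C)=O)=C[C@@]1(CC)C(=O)OC | intermediate
20 | methyl (1R,6S)-1,6-diethyl-6-[(1E,3E)-2-ethyl-4-phenylbuta-1,3-dien-1-yl]-3-[(1R)-1-hydroxyethyl]-4-methylcyclohexa-2,4-diene-1-carboxylate | CCC(/C=C/c1ccccc1)=C\[C@@]1(CC)C=C(C)C([C@@H](C)O)=C[C@@]1(CC)C(=O)OC | intermediate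
21 | (E)-1-iodobut-1-ene | CC/C=C/I | starting material
22 | methyl (1R,6S)-3-{(1R)-1-[(1E)-but-1-en-1-yloxy]ethyl}-1,6-diethyl-6-[(1E,3E)-2-ethyl-4-phenylbuta-1,3-dien-1-yl]-4-methylcyclohexa-2,4-diene-1-carboxylate | CCC(/C=C/c1ccccc1)=C\[C@@]1(CC)C=C(C)C([C@@H](C)O/C=C/CC)=C[C@@]1(CC)C(=O)OC | intermediate
23 | methyl (1R,2S,5E,6S)-1,2-diethyl-2-[(1E,3E)-2-ethyl-4-phenylbuta-1,3-dien-1-yl]-5-ethylidene-4-methyl-6-[(2S)-1-oxobutan-2-yl]cyclohex-3-ene-1-carboxylate | CCC(/C=C/c1ccccc1)=C\[C@@]1(CC)C=C(C)/C(=C/C)[C@H]([C@H](CC)C=O)[C@@]1(CC)C(=O)OC | intermediate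
24 | methyl (1R,3S,3aR,4R,5R,7aR)-3,4,5-triethyl-5-[(1E,3E)-2-ethyl-4-phenylbuta-1,3-dien-1-yl]-1,7-dimethyl-2-oxo-2,3,3a,4,5,7a-hexahydro-1H-indene-4-carboxylate | CCC(/C=C/c1ccccc1)=C\[C@@]1(CC)C=C(C)[C@@H]2[C@H]([C@H](CC)C(=O)[C@@H]2C)[C@@]1(CC)C(=O)OC | intermediate
25 | (1S,3S,3aR,4R,5R,7aR)-3,4,5-triethyl-5-[(1E,3E)-2-ethyl-4-phenylbuta-1,3-dien-1-yl]-1,7-dimethyl-2-oxo-2,3,3a,4,5,7a-hexahydro-1H-indene-4-carboxylic acid | CCC(/C=C/c1ccccc1)=C\[C@@]1(CC)C=C(C)[C@@H]2[C@H]([C@H](CC)C(=O)[C@H]2C)[C@@]1(CC)C(=O)O | target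

**Count and risks**

Total step count: 14. Longest linear sequence: 14 steps (1 to 25); 3, 11 and 21 enter as purchased reactants.

Steps most likely to fail:

Step 13 (Proposed new method). The acyl rhodium hydride may lose carbon monoxide before the hindered trisubstituted alkene inserts. Hydride may instead go to the far end of the diene, which would move the ring alkene into the ring fusion. The Claisen half may also leak through the minor rotamer and erode the transfer to C3a. The fallback uses known reactions and sets out from ketone 19. A TiCl4-mediated Mukaiyama–Michael addition of the tert-butyldimethylsilyl ketene acetal of methyl butanoate to the ring CH= carbon of 19 (the future C3a) should give, after aqueous work-up and enolisation of C7a to the trans arrangement, the 1,5-keto ester F1. Facial selectivity at C3a then rests on substrate control only. A McMurry keto ester coupling (TiCl3, LiAlH4, Et3N, DME, reflux) closes C1–C2 to the cyclic methyl enol ether F2. Mild aqueous acid hydrolyses F2 to ketone 24 as C1/C3 epimers, which step 14 converges.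

Step 2. The tetrasubstituted dienophile may simply not react before the silyloxydiene polymerises or loses its silyl group at the temperature needed. The fallback sets out from 3 and uses a far more nucleophilic diene. (1E)-3-[tert-Butyl(dimethyl)silyl]oxy-N,N,2-trimethylbuta-1,3-dien-1-amine F3 is made from 4-(dimethylamino)-3-methylbut-3-en-2-one with KN(SiMe3)2 and TBSCl. It should add to 3 below 60 °C, if need be by a stepwise Michael–Mannich path, to give the amino adduct F4. Dilute HCl removes the silyl group and dimethylamine to give the racemic enone anhydride F5. A 1,4-hydrosilylation with t-BuMe2SiH and RhCl(PPh3)3 (cat.) regenerates the regiodefined silyl enol ether, returning to 4.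

Step 3. Methanolysis at carbonyl groups flanked by two quaternary carbons may be slow or poorly discriminated, so the two enantiomers are not cleanly channelled into different constitutional isomers. The sense in which the alkaloid pairs enantiomer and regioisomer is to be established on the first run. The fallback sets out from 4 and separates the two tasks. Unselective methanolysis (MeOH, DMAP, CH2Cl2) gives the racemic hemiester F6 and its racemic regioisomer F7, which are separated on silica. F6 is then resolved by preparative chromatography on a chiral stationary phase to give 5.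

Further compounds
F1 | step 13 | methyl 5-acetyl-1,2-diethyl-2-[(1E,3E)-2-ethyl-4-phenylbuta-1,3-dien-1-yl]-6-(1-methoxy-1-oxobutan-2-yl)-4-methylcyclohex-3-ene-1-carboxylate (ring centres as in 24, acetyl and ester arm trans, arm centre as epimers) | CCC(/C=C/c1ccccc1)=C\[C@@]1(CC)C=C(C)[C@@H](C(C)=O)[C@H](C(CC)C(=O)OC)[C@@]1(CC)C(=O)OC
F2 | step 13 | methyl 3,4,5-triethyl-5-[(1E,3E)-2-ethyl-4-phenylbuta-1,3-dien-1-yl]-2-methoxy-1,7-dimethyl-3a,4,5,7a-tetrahydro-3H-indene-4-carboxylate (cyclic enol ether, ring centres as in 24, C3 as epimers) | CCC(/C=C/c1ccccc1)=C\[C@@]1(CC)C=C(C)[C@@H]2[C@H](C(CC)C(OC)=C2C)[C@@]1(CC)C(=O)OC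
F3 | step 2 | (1E)-3-[tert-butyl(dimethyl)silyl]oxy-N,N,2-trimethylbuta-1,3-dien-1-amine | CN(C)/C=C(\C)C(=C)O[Si](C)(C)C(C)(C)C
F4 | step 2 | rac-5-[tert-butyl(dimethyl)silyl]oxy-7-(dimethylamino)-3a,7a-diethyl-6-methyl-3a,4,7,7a-tetrahydro-2-benzofuran-1,3-dione (cis ring fusion, amino centre undefined) | O=C3[C@@]1(CC)C(N(C)C)C(C)=C(O[Si](C)(C)C(C)(C)C)C[C@@]1(CC)C(=O)O3
F5 | step 2 | rac-3a,7a-diethyl-6-methyl-3a,7a-dihydro-2-benzofuran-1,3,5(4H)-trione (cis ring fusion) | O=C3[C@@]1(CC)C=C(C)C(=O)C[C@@]1(CC)C(=O)O3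
F6 | step 3 | racemic form of 5 (both enantiomers) | OC(=O)[C@@]1(CC)CC(C)=C(O[Si](C)(C)C(C)(C)C)C[C@@]1(CC)C(=O)OC.OC(=O)[C@]1(CC)CC(C)=C(O[Si](C)(C)C(C)(C)C)C[C@]1(CC)C(=O)OC
F7 | step 3 | racemic 3-[tert-butyl(dimethyl)silyl]oxy-1,6-diethyl-6-(methoxycarbonyl)-4-methylcyclohex-3-ene-1-carboxylic acid, cis (regioisomeric hemiester, both enantiomers) | COC(=O)[C@@]1(CC)CC(C)=C(O[Si](C)(C)C(C)(C)C)C[C@@]1(CC)C(=O)O.COC(=O)[C@]1(CC)CC(C)=C(O[Si](C)(C)C(C)(C)C)C[C@]1(CC)C(=O)O
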